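We must decide whether this flask deserves more free catalyst or faster dissolving of its solid substrate.

solid substrate 0.54 M; second substrate 0.540 M; free catalyst 1.1 mM; time 10 h

    second substrate + free catalyst ⇌ catalyst intermediate B (K1 = 120 M⁻¹, k1 = 6.5 M⁻¹ min⁻¹)
    second substrate + catalyst intermediate A ⇌ idle complex, settled at all times (K2 = 3.9 M⁻¹)
    starting material + free catalyst ⇌ catalyst intermediate A (K3 = 1.1 M⁻¹, k3 = 7.9 M⁻¹ min⁻¹)
    catalyst intermediate B → free catalyst + second product (k4 = 15 min⁻¹)
    solid substrate ⇌ starting material, rate k5*(cs5 - [starting material]) while solid is left; crystals form when [starting material] > cs5 (cs5 = 0.37 M, k5 = 0.0063 min⁻¹)
    catalyst intermediate A ⇌ free catalyst + target (K6 = 5.8 M, k6 = 1.8 min⁻¹)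

1. how much target there is at 10 h, in percent of the solid substrate charged
2. concentration of starting material in solution at 1.0 h, in percent of saturation
3. the change that raises the amount of target at 10 h, in percent of the solid substrate charged most ("none" if none brings more than 2 percentage points) (spring / dusk / autumn / none)
4. amount of target at 10 h, in percent of the solid substrate charged, after dusk

- spring: doubling the amount of free catalyst, all else as stated
- dusk: doubling the dissolution coefficient of step 5, all else as stated
- autumn: doubling the solubility in step 5, all else as stated

- solid substrate is a solid; its amount is given per volume of the solution
- at the start none of the solid substrate is in solution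
- starting material means what is dissolved; the solid is not counted in it
- run time (flask): 10 h

Free catalyst turns dissolved starting material into target through catalyst intermediate A, while second substrate runs its own round through catalyst intermediate B. Two colleagues disagree about the slow passage.

The second colleague, whose side I take, says the catalyst round is the rate-limiting step. Catalyst intermediate A goes on to target in a fraction 0.200 of its passages and otherwise returns. With the solution at saturation and catalyst intermediate A counted as the one holder, a share 0.754 of the catalyst is free. The product of the forward constant of step 3, these two factors and the catalyst charge is the drain constant λ, the pseudo-first-order constant with which the catalyst draws dissolved starting material to target: 0.00131 min⁻¹. A solution saturated at once would then give 54.0% of target.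

The first colleague says the catalyst takes whatever arrives, so the solution stays near empty. The solid then dissolves at its full rate and is gone after 3.86 h, sooner than the run ends, so on this view the charge has passed on to target by the end of the run.

I treat the drain as a correction to the dissolving, since λ is smaller than the dissolution coefficient. Starting material then climbs towards a plateau of 0.306 M with the constant 0.00761 min⁻¹. This gives 30.3% of saturation at 1.0 h. Integrating λ over that curve gives 35.0% of target. I leave out the way back from target and the catalyst held by second substrate, so I read this as a high figure.

The same reckoning gives 43.1% for dusk and 62.1% for spring, so I choose spring. Autumn lies beyond this reckoning, since a doubled plateau exceeds the charge.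

The forecast gives 32% (29% to 35%), below my 35.0%, with 30.3% of saturation, 37% after dusk and spring as the best change, of which it says “the rate nearly doubles”.

The flask gives 32.2% of target and 36.9% after dusk. Starting material in this flask stands at 30.4% of saturation at 1.0 h. The best change is spring, worth 26 percentage points, against 9 points for autumn and 4.7 points for dusk.

In this flask λ stays below the dissolution coefficient of 0.0063 min⁻¹, and at 10.0 h starting material holds 56.9% of the charge against 32.2% as target, with 10.9% still solid. The dissolving view gets its region where the two constants draw close: in the neighbour flask with 0.0044 M of free catalyst, the same reckoning gives λ as 0.00526 min⁻¹, a fraction 0.835 of the coefficient, and after 10.0 h target stands at 79.9% and solid substrate at 0%.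

(The constants used here are assumed; the rest is arithmetic.)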